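One equivalent of nucleophile makes, as I take it, one equivalent of product, so at 0.800 equiv the nucleophile is the limiting reagent here.

common to all: electrophile 0.22 M
- south-east: nucleophile 0.80 equiv; free base 1.7 equiv; run made earlier
- north: nucleophile 0.80 equiv; free base 1.8 equiv; run made earlier
- green: nucleophile 0.800 equiv; free base 2.00 equiv; time 40 h
- violet: nucleophile 0.800 equiv; free base 2.60 equiv; time 40 h

| run | time / h | electrophile / % | product / % |
|---|---|---|---|
| south-east | 4.00 | 56.2 | 36.4 |
| south-east | 8.00 | 47.0 | 42.9 |
| south-east | 12.0 | 42.5 | 47.9 |
| south-east | 15.0 | 40.7 | 49.6 |
| south-east | 20.0 | 35.9 | 54.2 |
| north | 2.00 | 60.8 | 29.2 |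
| north | 5.00 | 53.0 | 38.5 |
| north | 10.0 | 44.4 | 44.3 |
| north | 15.0 | 40.7 | 49.4 |
| north | 20.0 | 38.1 | 54.5 |

(each reading ± 1 percentage point)

- part of the electrophile that has reacted at the end, green
- part of the electrophile that has reacted at the end, violet
- what raising the equivalents of free base from its lowest to its highest value here does to the part of the electrophile that has reacted (changes below 5 percentage points count as none) (no change / it rises / it falls)

- a reading or a percentage of product counts all its forms, free or not
- what has gone from electrophile into another species counts as reacted, even if it can come back
- a reading of electrophile is of its free form alone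

I read the runs as a ladder. On the first rung, at 2.00 h in the north run, electrophile and product together already fall short of the charge by 10 percentage points. At 20.0 h the two runs fall short by 8.7 points on average, so I treat this gap as flat and count it as reacted. On the next rung I take the reacted part to creep towards a ceiling, the nucleophile charge plus the gap, 88.7%.

The headroom under that ceiling reads 45 points at 4.00 h in the south-east run and 26 points at 20.0 h as the mean of both runs, a half-time of 19.8 h, read with the scatter of the readings. By 40 h I reckon it falls to half again, to 13 points, so I commit to 75.9% for green.

My ceiling has no term in free base, and the electrophile readings at 20.0 h differ by 2.2 points between 1.7 equiv and 1.8 equiv, with a scatter of 1 point on each reading. I therefore take zero base effect as my scale and give green and violet the same figure.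

The forecast gives 73% for green and 76% for violet, with no change; where I keep the two equal, it puts violet higher. Its ground for the trend: “Base seems to act mainly as a scavenger, in excess throughout”.

The flasks give 74.9% for green and 76.7% for violet, a change of 1.8 points, so no change.

    acid set free + free base ⇌ salt of the base (K = 25000 M⁻¹, k = 0.0750 M⁻¹ min⁻¹)
    electrophile + nucleophile → acid set free + product (k = 0.0310 M⁻¹ min⁻¹)
    nucleophile + acid set free ⇌ protonated nucleophile, settled at all times (K = 1800 M⁻¹)
    electrophile + product ⇌ idle adduct, settled at all times (K = 2.70 M⁻¹)

Green ends 14 points under the ceiling, against the 13 points of headroom I reckoned, and at 400 h, with 0% of its nucleophile left unbound, its answer is 86.1%, lower than 88.7%. The neighbour flask is green with 0.480 equiv of nucleophile, and the same sum, charge plus gap, puts its ceiling at 56.6%. Its reacted part at 40 h is 55.1%, which is 1.5 points under that ceiling, with 2.5% of its charged nucleophile still there unbound.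

All runs were computed on assumed constants, and the scatter is random.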